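**Retrosynthetic overview**
- The target is the 8α,9α-epoxide of a 4β-hydroxydauc-8-en-6α-yl benzoate: a cyclopentane (C1–C5) trans-fused to a cycloheptane (C1, C5–C10). The epoxide is traced back to the C8=C9 alkene, C9–H to a C9 enol triflate (from a C9 ketone with a C8 exocyclic methylene), and C5–H/C6–O to hydroboration of a C5=C6 alkene.
- Key disconnection: the bicyclic methylene dienone 19 is opened to the acyclic (Z)-bromotriene 13 plus CO. Three bonds form in one palladium cascade (C1–C5, C10–C9, C9–C8), the five-membered ring first, the seven-membered ring second.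
- Feature the plan rests on: C1 is a quaternary ring-fusion carbon, so palladium on C10 has no β-hydrogen once C1–C5 exists. C9 sits between C10 and C8 in the seven-membered ring and is oxygenated in the target, so it can enter as CO and leave its oxygen later through the enol triflate.
- Bromotriene 13 comes from terminal alkyne 11 and allyl bromide (syn-bromoallylation sets the Z-bromide). Alkyne 11 comes from (S)-terpinen-4-ol, which supplies the C4 carbinol stereocentre and C1–C6, by ozonolysis, methylenation and aldehyde-to-alkyne conversion.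

Key step: step 8

**Remarks**
- Numbering is that of the daucane skeleton: C1 ring-fusion carbon with methyl C15, C2/C3 cyclopentane CH2, C4 isopropyl carbinol, C5 ring-fusion CH, C6 benzoate carbon, C7 CH2, C8 (methyl C14) and C9 epoxide carbons, C10 CH2. β is the face that carries the C1 methyl, α the opposite face.
- (S)-Terpinen-4-ol is taken as a commercial chiral-pool material of high enantiomeric purity.
- Which antipode of BINAP is matched to C4 cannot be derived on paper. (R)-BINAP is written, and (S)-BINAP takes its place if it proves to be the matched one.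
- In the SMILES of the organopalladium intermediates 15–18 the bisphosphine on palladium is not drawn.

**Route**

Step 1
Reactants: 1 (S)-terpinen-4-ol
Product: 2 (S)-terpinen-4-yl triethylsilyl ether
Conditions: Et3SiOTf, 2,6-lutidine, CH2Cl2, 0 °C to rt
Reagents that add atoms: triethylsilyl trifluoromethanesulfonate, CC[Si](CC)(CC)OS(=O)(=O)C(F)(F)F
Why: Silyl ether formation with a silyl triflate and a hindered pyridine is the standard way to cap a hindered tertiary alcohol, and the C4 stereocentre is not touched.

Step 2
Reactants: 2 (S)-terpinen-4-yl triethylsilyl ether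
Product: 5 (5S)-7,7-dimethoxy-5-(propan-2-yl)-5-(triethylsilyloxy)heptan-2-one, via methoxy hydroperoxide aldehyde 3 (not isolated), via methoxy hydroperoxide acetal 4 (not isolated)
Conditions: O3, CH2Cl2/MeOH, −78 °C; TsOH·H2O (5 mol %), 0 °C to rt; NaHCO3, then Me2S, rt
Reagents that add atoms: ozone, [O-][O+]=O; methanol, CO
Why: Ozonolysis with unsymmetrical work-up (Criegee cleavage of the trisubstituted alkene to the C1 ketone oxide, trapped by methanol, and the free C6 aldehyde, which is acetalised before Me2S reduces the hydroperoxide) should deliver ketone and masked aldehyde differentiated in one flask, the doubly hindered tertiary silyl ether being expected to outlast the brief catalytic acid.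

Step 3
Reactants: 5 (5S)-7,7-dimethoxy-5-(propan-2-yl)-5-(triethylsilyloxy)heptan-2-one; 6 methyltriphenylphosphonium bromide
Product: 7 triethyl{[(3S)-1,1-dimethoxy-6-methyl-3-(propan-2-yl)hept-6-en-3-yl]oxy}silane
Conditions: 6, KOt-Bu, THF, 0 °C; then 5, 0 °C to rt
Reagents that add atoms: methyltriphenylphosphonium bromide (6), C[P+](c1ccccc1)(c1ccccc1)c1ccccc1.[Br-]
Why: Wittig methylenation of the methyl ketone installs C10 as the 1,1-disubstituted alkene while the acetal keeps the aldehyde out of reach and the γ-silyloxy group cannot be eliminated.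

Step 4
Reactants: 7 triethyl{[(3S)-1,1-dimethoxy-6-methyl-3-(propan-2-yl)hept-6-en-3-yl]oxy}silane
Product: 8 (3S)-6-methyl-3-(propan-2-yl)-3-(triethylsilyloxy)hept-6-enal
Conditions: PPTS (0.2 equiv), acetone/H2O 10:1, 45 °C
Reagents that add atoms: water, O
Why: Mild acid-catalysed acetal hydrolysis (transacetalisation to acetone) should free the aldehyde, PPTS being too weak to cleave the tertiary silyl ether or to move the 1,1-disubstituted alkene.

Step 5
Reactants: 8 (3S)-6-methyl-3-(propan-2-yl)-3-(triethylsilyloxy)hept-6-enal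
Product: 9 (3R)-6-methyl-3-(propan-2-yl)-3-(triethylsilyloxy)hepta-1,6-dien-1-yl trifluoromethanesulfonate (E/Z mixture)
Conditions: Tf2O, 2,6-di-tert-butyl-4-methylpyridine, CH2Cl2, 0 °C to rt
Reagents that add atoms: trifluoromethanesulfonic anhydride, O=S(=O)(OS(=O)(=O)C(F)(F)F)C(F)(F)F
Why: Enol triflate formation from an aldehyde by O-triflation and loss of a C5 proton to the hindered pyridine avoids an enolate, which could expel the β-silyloxy group, and both alkene isomers serve the next step.

Step 6
Reactants: 9 (3R)-6-methyl-3-(propan-2-yl)-3-(triethylsilyloxy)hepta-1,6-dien-1-yl trifluoromethanesulfonate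
Product: 11 triethyl{[(3R)-6-methyl-3-(propan-2-yl)hept-6-en-1-yn-3-yl]oxy}silane, via lithium acetylide 10 (not isolated)
Conditions: LiN(i-Pr)2 (2.5 equiv), THF, −78 to 0 °C; then H2O
Reagents that add atoms: lithium diisopropylamide, [Li]N(C(C)C)C(C)C (lithium in 10 only)
Why: Base-induced elimination of triflate from a primary alkenyl triflate (β-elimination, or α-elimination with 1,2-hydrogen shift of the Fritsch–Buttenberg–Wiechell type) gives the terminal alkyne, no allene being possible because C4 is quaternary, and excess amide holds the product as its acetylide until the quench.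

Step 7
Reactants: 11 triethyl{[(3R)-6-methyl-3-(propan-2-yl)hept-6-en-1-yn-3-yl]oxy}silane; 12 allyl bromide
Product: 13 triethyl{[(5R,6Z)-6-bromo-2-methyl-5-(propan-2-yl)deca-1,6,9-trien-5-yl]oxy}silane
Conditions: PdBr2(PhCN)2 (5 mol %), allyl bromide (10 equiv), DME, 0 °C to rt
Reagents that add atoms: allyl bromide (12), C=CCBr
Why: Palladium-catalysed bromoallylation of a terminal alkyne should proceed by syn-bromopalladation (Br to the internal carbon C5, palladium to C6), insertion of allyl bromide and β-bromide elimination, which places the allyl group cis to bromine (Z) and keeps palladium divalent so that the new C–Br bond is not attacked.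

Step 8
Reactants: 13 triethyl{[(5R,6Z)-6-bromo-2-methyl-5-(propan-2-yl)deca-1,6,9-trien-5-yl]oxy}silane; 14 carbon monoxide
Product: 19 4β-(triethylsilyloxy)dauca-5,8(14)-dien-9-one, via alkenylpalladium bromide 15 (not isolated), via neopentylpalladium bromide 16 (not isolated), via acylpalladium bromide 17 (not isolated), via alkylpalladium bromide 18 (not isolated)
Conditions: Pd(OAc)2 (10 mol %), (R)-BINAP (22 mol %), 1,2,2,6,6-pentamethylpiperidine (2 equiv), CO (1 atm), MeCN/toluene 1:1 (0.01 M), 75 °C
Reagents that add atoms: carbon monoxide (14), [C-]#[O+]; Pd(OAc)2, CC(=O)O[Pd]OC(C)=O (palladium in 15 to 18 only)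
Why: Proposed new method: zerovalent palladium formed from Pd(OAc)2 and BINAP inserts into the C5–Br bond (15), syn-carbopalladation of the C1=C10 alkene makes C1–C5 and the neopentyl complex 16, CO inserts into its Pd–C10 bond (17, C10–C9), the acyl group adds to the internal carbon of the vinyl group (18, C9–C8) and β-hydride elimination from C8 releases 19 while the amine takes up HBr. The closest known chemistry is the domino Heck–carbonylation through a neopentylpalladium intermediate and the ring-forming acylpalladation of alkenes to five- and six-membered ketones; their union with a seven-membered acylpalladation ended by β-hydride elimination is what is untested. The cyclopentane closes 5-exo-trig and the cycloheptenone 7-exo-trig. C1, the only new stereocentre, is set by C4: in the envelope-like insertion transition state the isopropyl group should lie pseudo-equatorial and the silyloxy group pseudo-axial, so palladium and C10 add to the face away from oxygen (methyl cis to O), a preference the matched BINAP antipode is meant to reinforce. The step needs 5-exo insertion to outrun CO insertion at 15 and CO insertion at 16 to outrun 3-exo attack on C5=C6, which 1 atm of CO and the missing β-hydrogen at the quaternary C1 should secure, and it needs C9 to reach C8, which the Z-alkene secures by holding the C7 arm cis to C1 while high dilution suppresses intermolecular acylpalladation. The hindered amine cannot intercept the acyl complex and is not expected to remove a C7 hydrogen, so the skipped methylene dienone should not slip into conjugation.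

Step 9
Reactants: 19 4β-(triethylsilyloxy)dauca-5,8(14)-dien-9-one
Product: 21 4β-(triethylsilyloxy)dauca-5,8-dien-9-yl trifluoromethanesulfonate, via lithium enolate 20 (not isolated)
Conditions: LiBH(s-Bu)3 (1.1 equiv), THF, −78 °C; then PhNTf2, −78 to 0 °C
Reagents that add atoms: LiBH(s-Bu)3, [Li+].CCC(C)[BH-](C(C)CC)C(C)CC (lithium in 20 only); N-phenylbis(trifluoromethanesulfonimide), O=S(=O)(N(c1ccccc1)S(=O)(=O)C(F)(F)F)C(F)(F)F
Why: Conjugate reduction of the unhindered exocyclic enone by the bulky borohydride gives the C8=C9 enolate regiospecifically (C14 becomes the methyl group), and enolate O-triflation fixes that double bond position as the enol triflate.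

Step 10
Reactants: 21 4β-(triethylsilyloxy)dauca-5,8-dien-9-yl trifluoromethanesulfonate
Product: 23 6α-hydroxy-4β-(triethylsilyloxy)-5α-dauc-8-en-9-yl trifluoromethanesulfonate, via C6 alkylborane 22 (not isolated)
Conditions: BH3·THF, THF, 0 °C to rt; then NaBO3·4H2O, THF/H2O, rt
Reagents that add atoms: borane–tetrahydrofuran, [BH3-][O+]1CCCC1 (boron in 22 only); sodium perborate tetrahydrate, [Na+].[O-]OB=O
Why: Hydroboration–oxidation puts boron on C6 and hydrogen on C5 in a syn addition that should come from the α-face, because the β-face of C5=C6 carries both the C1 methyl and the C4 silyloxy group (as in hydroboration anti to an angular methyl). This sets 5α-H (trans ring fusion) and, after oxidation with retention, 6α-OH, while the electron-poor tetrasubstituted enol triflate is left alone.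

Step 11
Reactants: 23 6α-hydroxy-4β-(triethylsilyloxy)-5α-dauc-8-en-9-yl trifluoromethanesulfonate; 24 benzoyl chloride
Product: 25 6α-benzoyloxy-4β-(triethylsilyloxy)-5α-dauc-8-en-9-yl trifluoromethanesulfonate
Conditions: BzCl, DMAP (0.3 equiv), pyridine, CH2Cl2, 0 °C to rt
Reagents that add atoms: benzoyl chloride (24), O=C(Cl)c1ccccc1
Why: DMAP-catalysed acylation (nucleophilic catalysis) esterifies the only free hydroxyl without touching any stereocentre.

Step 12
Reactants: 25 6α-benzoyloxy-4β-(triethylsilyloxy)-5α-dauc-8-en-9-yl trifluoromethanesulfonate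
Product: 26 4β-(triethylsilyloxy)-5α-dauc-8-en-6α-yl benzoate
Conditions: Pd(OAc)2 (5 mol %), PPh3 (10 mol %), HCO2H, n-Bu3N, DMF, 60 °C
Reagents that add atoms: none
Why: Palladium-catalysed formate reduction of an enol triflate (oxidative addition, formate exchange, decarboxylation, reductive elimination of C9–H) leaves the C8=C9 alkene in place, and the benzoate is homoallylic and so cannot ionise.

Step 13
Reactants: 26 4β-(triethylsilyloxy)-5α-dauc-8-en-6α-yl benzoate
Product: 27 4β-hydroxy-5α-dauc-8-en-6α-yl benzoate
Conditions: HF·pyridine, pyridine/THF, 0 °C to rt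
Reagents that add atoms: none
Why: Fluoride-driven desilylation cleaves the tertiary silyl ether while benzoate and alkene are inert, and it is placed before the epoxidation so that HF never meets the epoxide.

Step 14
Reactants: 27 4β-hydroxy-5α-dauc-8-en-6α-yl benzoate
Product: 28 8α,9α-epoxy-4β-hydroxy-5α-daucan-6α-yl benzoate (CNP0340059.1)
Conditions: mCPBA, NaHCO3, CH2Cl2, 0 °C
Reagents that add atoms: 3-chloroperoxybenzoic acid, O=C(OO)c1cccc(Cl)c1
Why: Prilezhaev epoxidation of the trisubstituted C8=C9 alkene should occur on the α-face, because in the trans-fused ring system the C1 methyl is pseudo-axial over the β-face next to C9 while the 6α-benzoate is equatorial, and the bicarbonate buffer protects the epoxide from acid.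

**Compound list**
1 | (S)-terpinen-4-ol | CC(C)[C@]1(O)CCC(C)=CC1 | starting material
2 | (S)-terpinen-4-yl triethylsilyl ether | CC(C)[C@]1(O[Si](CC)(CC)CC)CCC(C)=CC1 | intermediate
3 | (3S)-6-hydroperoxy-6-methoxy-3-(propan-2-yl)-3-(triethylsilyloxy)heptanal, C6 epimers (formed in the flask) | CC(OC)(OO)CC[C@@](O[Si](CC)(CC)CC)(C(C)C)CC=O | intermediate
4 | (5S)-2-hydroperoxy-2,7,7-trimethoxy-5-(propan-2-yl)-5-(triethylsilyloxy)heptane, C2 epimers (formed in the flask) | CC(OC)(OO)CC[C@@](O[Si](CC)(CC)CC)(C(C)C)CC(OC)OC | intermediate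
5 | (5S)-7,7-dimethoxy-5-(propan-2-yl)-5-(triethylsilyloxy)heptan-2-one | CC(=O)CC[C@@](O[Si](CC)(CC)CC)(C(C)C)CC(OC)OC | intermediate
6 | methyltriphenylphosphonium bromide | C[P+](c1ccccc1)(c1ccccc1)c1ccccc1.[Br-] | starting material
7 | triethyl{[(3S)-1,1-dimethoxy-6-methyl-3-(propan-2-yl)hept-6-en-3-yl]oxy}silane | C=C(C)CC[C@@](O[Si](CC)(CC)CC)(C(C)C)CC(OC)OC | intermediate
8 | (3S)-6-methyl-3-(propan-2-yl)-3-(triethylsilyloxy)hept-6-enal | C=C(C)CC[C@@](O[Si](CC)(CC)CC)(C(C)C)CC=O | intermediate
9 | (3R)-6-methyl-3-(propan-2-yl)-3-(triethylsilyloxy)hepta-1,6-dien-1-yl trifluoromethanesulfonate, E/Z mixture | C=C(C)CC[C@@](O[Si](CC)(CC)CC)(C(C)C)C=COS(=O)(=O)C(F)(F)F | intermediate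
10 | lithium acetylide of 11 (formed in the flask) | C=C(C)CC[C@@](O[Si](CC)(CC)CC)(C(C)C)C#C[Li] | intermediate
11 | triethyl{[(3R)-6-methyl-3-(propan-2-yl)hept-6-en-1-yn-3-yl]oxy}silane | C=C(C)CC[C@@](O[Si](CC)(CC)CC)(C(C)C)C#C | intermediate
12 | allyl bromide | C=CCBr | starting material
13 | triethyl{[(5R,6Z)-6-bromo-2-methyl-5-(propan-2-yl)deca-1,6,9-trien-5-yl]oxy}silane (acyclic bromotriene; Br on C5, cis to C7) | C=C(C)CC[C@@](O[Si](CC)(CC)CC)(C(C)C)/C(Br)=C/CC=C | intermediate
14 | carbon monoxide | [C-]#[O+] | starting material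
15 | alkenylpalladium bromide from insertion into C5–Br (formed in the flask) | C=C(C)CC[C@@](O[Si](CC)(CC)CC)(C(C)C)/C([Pd]Br)=C/CC=C | intermediate
16 | neopentylpalladium bromide: cyclopentane with C1 methyl cis to the C4 oxygen, palladium on C10, exocyclic C5=C6 with C7 cis to C1 (formed in the flask) | CC(C)[C@]1(O[Si](CC)(CC)CC)CC[C@](C)(C[Pd]Br)/C1=C\CC=C | intermediate
17 | acylpalladium bromide, palladium on the C9 carbonyl (formed in the flask) | CC(C)[C@]1(O[Si](CC)(CC)CC)CC[C@](C)(CC(=O)[Pd]Br)/C1=C\CC=C | intermediate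
18 | bicyclic alkylpalladium bromide, palladium on C14, C8 epimers (formed in the flask) | CC(C)[C@]1(O[Si](CC)(CC)CC)CC[C@]2(C)CC(=O)C(C[Pd]Br)CC=C21 | intermediate
19 | 4β-(triethylsilyloxy)dauca-5,8(14)-dien-9-one (hydroazulen-9-one with C5=C6 and C8 exocyclic methylene; C1 methyl cis to the C4 oxygen) | CC(C)[C@]1(O[Si](CC)(CC)CC)CC[C@]2(C)CC(=O)C(=C)CC=C21 | intermediate
20 | lithium C8=C9 enolate of the C14-reduced ketone (formed in the flask) | CC(C)[C@]1(O[Si](CC)(CC)CC)CC[C@]2(C)CC(O[Li])=C(C)CC=C21 | intermediate
21 | 4β-(triethylsilyloxy)dauca-5,8-dien-9-yl trifluoromethanesulfonate | CC(C)[C@]1(O[Si](CC)(CC)CC)CC[C@]2(C)CC(OS(=O)(=O)C(F)(F)F)=C(C)CC=C21 | intermediate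
22 | C6α alkylborane with 5α-H (formed in the flask) | CC(C)[C@]1(O[Si](CC)(CC)CC)CC[C@]2(C)CC(OS(=O)(=O)C(F)(F)F)=C(C)C[C@H](B)[C@H]21 | intermediate
23 | 6α-hydroxy-4β-(triethylsilyloxy)-5α-dauc-8-en-9-yl trifluoromethanesulfonate | CC(C)[C@]1(O[Si](CC)(CC)CC)CC[C@]2(C)CC(OS(=O)(=O)C(F)(F)F)=C(C)C[C@H](O)[C@H]21 | intermediate
24 | benzoyl chloride | O=C(Cl)c1ccccc1 | starting material
25 | 6α-benzoyloxy-4β-(triethylsilyloxy)-5α-dauc-8-en-9-yl trifluoromethanesulfonate | CC(C)[C@]1(O[Si](CC)(CC)CC)CC[C@]2(C)CC(OS(=O)(=O)C(F)(F)F)=C(C)C[C@H](OC(=O)c3ccccc3)[C@H]21 | intermediate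
26 | 4β-(triethylsilyloxy)-5α-dauc-8-en-6α-yl benzoate | CC(C)[C@]1(O[Si](CC)(CC)CC)CC[C@]2(C)CC=C(C)C[C@H](OC(=O)c3ccccc3)[C@H]21 | intermediate
27 | 4β-hydroxy-5α-dauc-8-en-6α-yl benzoate | CC(C)[C@]1(O)CC[C@]2(C)CC=C(C)C[C@H](OC(=O)c3ccccc3)[C@H]21 | intermediate
28 | 8α,9α-epoxy-4β-hydroxy-5α-daucan-6α-yl benzoate (CNP0340059.1) | CC(C)[C@]1(O)CC[C@]2(C)C[C@@H]3O[C@]3(C)C[C@H](OC(=O)c3ccccc3)[C@H]21 | target

**Step count**
Total: 14 steps. Longest linear sequence: 14 steps (1 to 28).

**Steps most likely to fail**

1. Step 8 (the cascade). What may go wrong: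
   - the acylpalladium may not close the seven-membered ring and instead decarbonylate, form a ketene or be hydrolysed;
   - CO may insert before the 5-exo cyclisation;
   - the neopentylpalladium may attack C5=C6 (cyclopropanation and ring enlargement);
   - the face selectivity at C1 may be poor;
   - the methylene dienone may isomerise into conjugation.

   Fallback, from 13 back to 19, with the cascade cut after its known half. Under the same catalyst and base with CO (1 atm) in MeCN/MeOH, 5-exo Heck cyclisation and methoxycarbonylation of the neopentylpalladium (a known domino Heck–alkoxycarbonylation) should give the methyl ester F1. i-Bu2AlH at −78 °C would reduce it to the aldehyde F2, and NH2OH·HCl/pyridine would give the oxime F3. NaOCl in CH2Cl2 would generate the nitrile oxide F4, which should add across the vinyl group in an intramolecular nitrile oxide cycloaddition (C9–C8 bond, seven-membered carbocycle) to the isoxazoline F5. Mo(CO)6 in wet MeCN would cleave the N–O bond and hydrolyse the imine to the β-hydroxy ketone F6. MsCl/Et3N followed by DBU would eliminate to 19.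

2. Step 10 (hydroboration). What may go wrong: poor facial selectivity of borane addition, since the α-face is not free either (the isopropyl group on C4 and C10 lie there); addition from the β-face would give the cis-fused 6β-alcohol.

   Fallback, from 21 back to 27, with the face fixed by a directing group and two inversions. HF·pyridine would free the tertiary allylic alcohol F7. VO(acac)2/t-BuOOH should epoxidise C5=C6 syn to that hydroxyl, giving the 5β,6β-epoxide F8. Cp2TiCl (the trivalent titanium reagent made from Cp2TiCl2 and Zn) with 1,4-cyclohexadiene would open the epoxide at C5 to the tertiary radical. This radical should take its hydrogen on the α-face, away from the titanium alkoxide, the methyl and the hydroxyl, giving the 5α-H, 6β-alcohol F9. A Mitsunobu reaction with benzoic acid (PPh3, DIAD) would invert C6 to the 6α-benzoate F10. Formate reduction of the triflate (Pd(OAc)2, PPh3, HCO2H, n-Bu3N) would give 27.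

3. Step 7 (bromoallylation). What may go wrong: reversed regiochemistry or incomplete syn-selectivity of the bromopalladation at the hindered alkyne, competing insertion of the tethered alkene, or loss of the silyl ether to adventitious HBr.

   Fallback, from 11 back to 13. Bu4NF would give the alkynol F11. CuI/K2CO3/NaI with allyl bromide (12) in DMF would allylate the alkyne terminus to the enynol F12. [Cp*RuCl]4 with Bu3SnH should effect hydroxyl-directed trans-hydrostannation, with tin on the carbon next to the carbinol, to give the (Z)-stannane F13. NBS at −78 °C would exchange tin for bromine with retention to the bromo alcohol F14. Et3SiOTf/2,6-lutidine would return 13.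

**Further compounds**
F1 | step 8 | methyl ester of the monocyclic Heck–carbonylation product (CH2CO2Me and methyl on C1, exocyclic C5=C6 with C7 cis to C1) | CC(C)[C@]1(O[Si](CC)(CC)CC)CC[C@](C)(CC(=O)OC)/C1=C\CC=C
F2 | step 8 | corresponding C9 aldehyde | CC(C)[C@]1(O[Si](CC)(CC)CC)CC[C@](C)(CC=O)/C1=C\CC=C
F3 | step 8 | corresponding C9 aldoxime | CC(C)[C@]1(O[Si](CC)(CC)CC)CC[C@](C)(CC=NO)/C1=C\CC=C
F4 | step 8 | corresponding C9 nitrile oxide (formed in the flask) | CC(C)[C@]1(O[Si](CC)(CC)CC)CC[C@](C)(CC#[N+][O-])/C1=C\CC=C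
F5 | step 8 | tricyclic isoxazoline (C9=N, O on C14, new C8–C9 bond), C8 epimers | CC(C)[C@]1(O[Si](CC)(CC)CC)CC[C@]2(C)CC3=NOCC3CC=C21
F6 | step 8 | 14-hydroxy-4β-(triethylsilyloxy)dauc-5-en-9-one, C8 epimers | CC(C)[C@]1(O[Si](CC)(CC)CC)CC[C@]2(C)CC(=O)C(CO)CC=C21
F7 | step 10 | 4β-hydroxydauca-5,8-dien-9-yl trifluoromethanesulfonate | CC(C)[C@]1(O)CC[C@]2(C)CC(OS(=O)(=O)C(F)(F)F)=C(C)CC=C21
F8 | step 10 | 5β,6β-epoxy-4β-hydroxydauc-8-en-9-yl trifluoromethanesulfonate | CC(C)[C@]1(O)CC[C@]2(C)CC(OS(=O)(=O)C(F)(F)F)=C(C)C[C@H]3O[C@]321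
F9 | step 10 | 4β,6β-dihydroxy-5α-dauc-8-en-9-yl trifluoromethanesulfonate | CC(C)[C@]1(O)CC[C@]2(C)CC(OS(=O)(=O)C(F)(F)F)=C(C)C[C@@H](O)[C@H]21
F10 | step 10 | 6α-benzoyloxy-4β-hydroxy-5α-dauc-8-en-9-yl trifluoromethanesulfonate | CC(C)[C@]1(O)CC[C@]2(C)CC(OS(=O)(=O)C(F)(F)F)=C(C)C[C@H](OC(=O)c3ccccc3)[C@H]21
F11 | step 7 | (3R)-6-methyl-3-(propan-2-yl)hept-6-en-1-yn-3-ol | C=C(C)CC[C@@](O)(C(C)C)C#C
F12 | step 7 | (5R)-2-methyl-5-(propan-2-yl)deca-1,9-dien-6-yn-5-ol | C=C(C)CC[C@@](O)(C(C)C)C#CCC=C
F13 | step 7 | (5R,6Z)-2-methyl-5-(propan-2-yl)-6-(tributylstannyl)deca-1,6,9-trien-5-ol | C=C(C)CC[C@@](O)(C(C)C)/C(=C/CC=C)[Sn](CCCC)(CCCC)CCCC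
F14 | step 7 | (5R,6Z)-6-bromo-2-methyl-5-(propan-2-yl)deca-1,6,9-trien-5-ol | C=C(C)CC[C@@](O)(C(C)C)/C(Br)=C/CC=C
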